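**Plan**

- Retrosynthesis: the C12 acid goes back to an acrolein acetal and the C9 ester to acid 23; the C7–C11 bond is cut (axial cuprate addition to a 7-en-9-one); then the C5–C10 bond; last the C6–C7 and C7–C8 bonds of a ten-membered ring.
- Enabling feature: the array O–C9–C10(CH3)–C5–C4(CH3)–O. Each end of the C5–C10 bond has an oxygen-bearing neighbour, and C10 and C4 can both carry a tertiary cation. Without the C7 appendage, the periphery C1–C10 of rings A and B is the symmetric (1E,6E)-1,7-dimethylcyclodeca-1,6-diene, whose alkenes C9=C10 and C4=C5 are equivalent.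
- Forward: hepta-1,6-diyne → E,E bis-allylic dibromide → ten-membered ring by double alkylation of bis(phenylsulfonyl)methane → diene → monoepoxide → rings A and B together by one transannular epoxide–olefin cyclisation ended by water → enone → side chain → ester → acid.
- Stereochemistry: Shi epoxidation sets C9/C10 and is the only source of absolute configuration for the core. The ring closure relays it to C10 (inversion), C5 and C4. C7 comes from stereoelectronic axial conjugate addition. C9 is then re-set (oxidation, equatorial hydride delivery) to the axial 9α oxygen. The acyl stereocentre is bought in with (S)-1-bromo-2-methylbutane.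

Key step: step 6

Remark: positions are given in eudesmane numbering (C10 carries the angular methyl, C5 is the ring-fusion CH, C4 the carbinol carbon, C9 the oxygenated carbon next to C10, C7 the side-chain carbon; α/β with the C10 methyl β); 16, 21 and the L-fructose-derived Shi ketone are taken to be catalogue compounds.

**Route**

Step 1
Reactants: 1 hepta-1,6-diyne
Product: 4 (2E,7E)-3,7-dimethylnona-2,7-diene-1,9-diol, via bis(dimethylalanyl)diene 2 (not isolated), via dilithium bis(alanate) 3 (not isolated)
Conditions: Me3Al (4 equiv), Cp2ZrCl2 (0.4 equiv), CH2Cl2, 0 °C → rt; n-BuLi (2.1 equiv), THF/hexane, −78 °C; (CH2O)n, −78 °C → rt; H2O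
Reagents that add atoms: trimethylaluminium C[Al](C)C; formaldehyde (as paraformaldehyde) C=O
Why: Zr-catalysed Negishi carboalumination adds methyl and aluminium syn across each terminal alkyne with methyl on the internal carbon, so both trisubstituted alkenes should form E, and the alkenylalanate is hydroxymethylated by formaldehyde with retention.

Step 2
Reactants: 4 (2E,7E)-3,7-dimethylnona-2,7-diene-1,9-diol
Product: 5 (2E,7E)-1,9-dibromo-3,7-dimethylnona-2,7-diene
Conditions: PBr3 (0.8 equiv), Et2O, −10 °C; used crude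
Reagents that add atoms: phosphorus tribromide BrP(Br)Br
Why: SN2 bromination of primary allylic alcohols with PBr3 at low temperature (the geraniol-to-geranyl bromide reaction type) should keep the E geometry and avoid allylic transposition.

Step 3
Reactants: 5 (2E,7E)-1,9-dibromo-3,7-dimethylnona-2,7-diene; 6 bis(phenylsulfonyl)methane
Product: 8 (1E,6E)-1,7-dimethyl-4,4-bis(phenylsulfonyl)cyclodeca-1,6-diene, via open-chain monoalkylated bromide 7 (not isolated)
Conditions: Cs2CO3 (4 equiv), DMF, 5 and 6 added together by syringe pump (final 0.005 M), 50 °C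
Reagents that add atoms: none
Why: Double SN2 alkylation of the doubly stabilised carbanion by the two primary allylic bromides, the second one closing the ten-membered ring under high dilution (intramolecular allylic alkylation of a stabilised carbanion, the ring-closure type used for E,E-cyclodecadienes); the two E alkenes and the geminal sulfones should lower the transannular and entropic cost.

Step 4
Reactants: 8 (1E,6E)-1,7-dimethyl-4,4-bis(phenylsulfonyl)cyclodeca-1,6-diene
Product: 9 (1E,6E)-1,7-dimethylcyclodeca-1,6-diene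
Conditions: Mg (activated), MeOH/THF, 50 °C; aq. NH4Cl
Reagents that add atoms: none
Why: Dissolving-metal reductive desulfonylation (Mg/MeOH) cleaves both C–S bonds by successive electron transfer and protonation, and the isolated trisubstituted alkenes should be inert.

Step 5
Reactants: 9 (1E,6E)-1,7-dimethylcyclodeca-1,6-diene
Product: 10 (1S,5E,10S)-1,5-dimethyl-11-oxabicyclo[8.1.0]undec-5-ene
Conditions: L-fructose-derived Shi ketone (1,2:4,5-di-O-isopropylidene-β-L-erythro-2,3-hexodiulo-2,6-pyranose, 30 mol %), Oxone (2KHSO5·KHSO4·K2SO4, 0.7 equiv KHSO5), K2CO3, n-Bu4NHSO4 (cat.), Na2B4O7/Na2EDTA buffer (pH 10.5), MeCN/CH2(OMe)2, −10 °C; unreacted 9 recycled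
Reagents that add atoms: potassium peroxymonosulfate (Oxone) [K+].[O-]S(=O)(=O)OO
Why: Shi epoxidation (chiral dioxirane, spiro transition state), for which E-trisubstituted alkenes are the best substrate class; the two alkenes of 9 are homotopic on the time average, so attack on either gives the same monoepoxide, the L-fructose-derived ketone is the enantiomer that the spiro model assigns to the (S,S) epoxide, and substoichiometric oxidant limits bis-epoxidation.

Step 6
Reactants: 10 (1S,5E,10S)-1,5-dimethyl-11-oxabicyclo[8.1.0]undec-5-ene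
Product: 12 (1R,4aS,5S,8aR)-1,4a-dimethyldecahydronaphthalene-1,5-diol, via tertiary C4 carbocation 11 (not isolated)
Conditions: TsOH·H2O (10 mol %), acetone/H2O (5:1), 0 °C
Reagents that add atoms: water O
Why: Protonation of the epoxide lets the tertiary C10–O bond ionise while the transannular C4=C5 alkene attacks C10 through C5 from the face opposite to oxygen, and the resulting tertiary C4 cation 11 is captured by water; this is the acid-mediated transannular epoxide–olefin (cation–olefin) cyclisation known for cyclodecadiene monoepoxides, as in epoxygermacrene-to-eudesmanediol conversions. Ring B closes 6-exo on the alkene (epoxide C–O bond endo) and ring A closes 6-endo on the alkene (epoxide C–O bond exo), both through chair arrangements. C9 keeps the epoxide configuration and C10 is set by inversion, which with the E epoxide puts O9 equatorial and the C10 methyl axial; C5 follows from the E geometry of C4=C5 within the chair–chair array (H5 anti to the methyl, trans-decalin), and C4 from anti addition across the alkene, water entering equatorially on the face away from the axial C10 methyl. The step needs Markovnikov bond formation at both termini, trans- over cis-annulation, and capture by water over proton loss. The first is secured because C10 and C4 are the only tertiary sites, so the alternative C9–C5 or C10–C4 bonds would need secondary cations; the second is expected, not guaranteed, because only the trans array keeps C9 equatorial on ring A and C4 equatorial on ring B, whereas the cis array makes both axial. The third is favoured by the aqueous medium and is the weak point dealt with under the fallbacks.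

Step 7
Reactants: 12 (1R,4aS,5S,8aR)-1,4a-dimethyldecahydronaphthalene-1,5-diol
Product: 13 (4aR,5R,8aS)-5-hydroxy-5,8a-dimethyloctahydronaphthalen-1(2H)-one
Conditions: Dess–Martin periodinane, NaHCO3, CH2Cl2, rt
Reagents that add atoms: none
Why: Dess–Martin oxidation converts the secondary C9 alcohol to the ketone, and the tertiary C4 hydroxyl cannot be oxidised.

Step 8
Reactants: 13 (4aR,5R,8aS)-5-hydroxy-5,8a-dimethyloctahydronaphthalen-1(2H)-one
Product: 14 trimethyl{[(4aR,5R,8aS)-5,8a-dimethyl-5-[(trimethylsilyl)oxy]-3,4,4a,5,6,7,8,8a-octahydronaphthalen-1-yl]oxy}silane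
Conditions: TMSOTf (2.5 equiv), Et3N (4 equiv), CH2Cl2, 0 °C; used crude
Reagents that add atoms: trimethylsilyl trifluoromethanesulfonate C[Si](C)(C)OS(=O)(=O)C(F)(F)F
Why: Soft enolisation and silylation gives the only possible enol silane (toward C8, since C10 is quaternary) and silylates the tertiary C4 hydroxyl in the same operation, which protects it until step 14.

Step 9
Reactants: 14 trimethyl{[(4aR,5R,8aS)-5,8a-dimethyl-5-[(trimethylsilyl)oxy]-3,4,4a,5,6,7,8,8a-octahydronaphthalen-1-yl]oxy}silane
Product: 15 (4aR,5R,8aS)-5,8a-dimethyl-5-[(trimethylsilyl)oxy]-4a,5,6,7,8,8a-hexahydronaphthalen-1(4H)-one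
Conditions: Pd(OAc)2 (1.05 equiv), MeCN, rt
Reagents that add atoms: none
Why: Saegusa–Ito oxidation, in which the palladium enolate undergoes β-hydride elimination toward C7, the only adjacent carbon that bears hydrogen, to give the C7=C8 enone.

Step 10
Reactants: 15 (4aR,5R,8aS)-5,8a-dimethyl-5-[(trimethylsilyl)oxy]-4a,5,6,7,8,8a-hexahydronaphthalen-1(4H)-one; 16 2-bromo-3,3-diethoxyprop-1-ene
Product: 19 (3R,4aR,5R,8aS)-3-(3,3-diethoxyprop-1-en-2-yl)-5,8a-dimethyl-5-[(trimethylsilyl)oxy]octahydronaphthalen-1(2H)-one, via (3,3-diethoxyprop-1-en-2-yl)lithium 17 (not isolated), via lithium bis(3,3-diethoxyprop-1-en-2-yl)cuprate 18 (not isolated)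
Conditions: 16, t-BuLi (2 equiv), Et2O, −78 °C; CuBr·SMe2 (0.5 equiv per organolithium), −78 → −45 °C; then 15, Et2O/THF, −78 °C; aq. NH4Cl
Reagents that add atoms: none
Why: Conjugate addition of a Gilman cuprate (an acrolein α-anion equivalent) should occur by stereoelectronically controlled axial attack on the trans-fused cyclohexenone, anti to the equatorial C5–C4 bond (the trans-3,5 rule for 5-substituted cyclohexenones), which places the three-carbon unit axial and α at C7, syn to H5 and anti to the angular methyl.

Step 11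
Reactants: 19 (3R,4aR,5R,8aS)-3-(3,3-diethoxyprop-1-en-2-yl)-5,8a-dimethyl-5-[(trimethylsilyl)oxy]octahydronaphthalen-1(2H)-one
Product: 20 (1R,3R,4aR,5R,8aS)-3-(3,3-diethoxyprop-1-en-2-yl)-5,8a-dimethyl-5-[(trimethylsilyl)oxy]decahydronaphthalen-1-ol
Conditions: LiBH(s-Bu)3 (L-selectride), THF, −78 °C; H2O
Reagents that add atoms: none
Why: The bulky trialkylborohydride should attack the C9 carbonyl from the equatorial β side because the axial trajectory is closed by the syn-axial C7 substituent, which gives the axial 9α alcohol cis to the side chain.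

Step 12
Reactants: 21 (S)-1-bromo-2-methylbutane
Product: 23 (S)-3-methylpentanoic acid, via [(2S)-2-methylbutyl]magnesium bromide 22 (not isolated)
Conditions: Mg, Et2O, reflux; CO2 (dry ice), −78 °C; aq. HCl
Reagents that add atoms: carbon dioxide O=C=O
Why: Grignard formation and carboxylation take place at the primary carbon, so the adjacent stereocentre is untouched and the S descriptor is kept.

Step 13
Reactants: 20 (1R,3R,4aR,5R,8aS)-3-(3,3-diethoxyprop-1-en-2-yl)-5,8a-dimethyl-5-[(trimethylsilyl)oxy]decahydronaphthalen-1-ol; 23 (S)-3-methylpentanoic acid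
Product: 25 (1R,3R,4aR,5R,8aS)-3-(3,3-diethoxyprop-1-en-2-yl)-5,8a-dimethyl-5-[(trimethylsilyl)oxy]decahydronaphthalen-1-yl (3S)-3-methylpentanoate, via (3S)-3-methylpentanoic 2,4,6-trichlorobenzoic anhydride 24 (not isolated)
Conditions: 2,4,6-trichlorobenzoyl chloride, Et3N, THF, rt; then 20, DMAP, toluene, 60 °C
Reagents that add atoms: none
Why: Yamaguchi esterification through the mixed anhydride and DMAP acyl transfer should acylate the hindered axial secondary alcohol with retention at C9, while the C4 oxygen is silylated and the acetal is stable to base.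

Step 14
Reactants: 25 (1R,3R,4aR,5R,8aS)-3-(3,3-diethoxyprop-1-en-2-yl)-5,8a-dimethyl-5-[(trimethylsilyl)oxy]decahydronaphthalen-1-yl (3S)-3-methylpentanoate
Product: 26 (1R,3R,4aR,5R,8aS)-5-hydroxy-5,8a-dimethyl-3-(3-oxoprop-1-en-2-yl)decahydronaphthalen-1-yl (3S)-3-methylpentanoate
Conditions: TsOH·H2O (0.2 equiv), acetone/H2O (10:1), rt
Reagents that add atoms: water O
Why: Acid-catalysed hydrolysis of the vinyl-substituted diethyl acetal (through a conjugated oxocarbenium ion) and of the tertiary trimethylsilyl ether under conditions that should leave the ester and the tertiary alcohol intact.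

Step 15
Reactants: 26 (1R,3R,4aR,5R,8aS)-5-hydroxy-5,8a-dimethyl-3-(3-oxoprop-1-en-2-yl)decahydronaphthalen-1-yl (3S)-3-methylpentanoate
Product: 27 2-[(2R,4R,4aS,8R,8aR)-8-hydroxy-4a,8-dimethyl-4-{[(3S)-3-methylpentanoyl]oxy}decahydronaphthalen-2-yl]prop-2-enoic acid (CNP0471281.2)
Conditions: NaClO2, NaH2PO4, 2-methylbut-2-ene, t-BuOH/H2O, 0 °C → rt
Reagents that add atoms: sodium chlorite [Na+].[O-]Cl=O
Why: Pinnick oxidation converts the α-substituted acrolein to the acrylic acid without touching the alkene, the tertiary alcohol or the ester, the alkene scavenger removing hypochlorous acid.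

**Compound list**

1 | hepta-1,6-diyne | C#CCCCC#C | starting material
2 | (1E,6E)-1,7-bis(dimethylalanyl)-2,6-dimethylhepta-1,6-diene | C[Al](C)/C=C(\C)CCC/C(C)=C/[Al](C)C | intermediate
3 | dilithium bis(butyl)alanate of 2 | [Li+].[Li+].CCCC[Al-](C)(C)/C=C(\C)CCC/C(C)=C/[Al-](C)(C)CCCC | intermediate
4 | (2E,7E)-3,7-dimethylnona-2,7-diene-1,9-diol | OC/C=C(\C)CCC/C(C)=C/CO | intermediate
5 | (2E,7E)-1,9-dibromo-3,7-dimethylnona-2,7-diene | BrC/C=C(\C)CCC/C(C)=C/CBr | intermediate
6 | bis(phenylsulfonyl)methane | O=S(=O)(CS(=O)(=O)c1ccccc1)c1ccccc1 | starting material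
7 | (3E,8E)-10-bromo-4,8-dimethyl-1,1-bis(phenylsulfonyl)deca-3,8-diene | BrC/C=C(\C)CCC/C(C)=C/CC(S(=O)(=O)c1ccccc1)S(=O)(=O)c1ccccc1 | intermediate
8 | (1E,6E)-1,7-dimethyl-4,4-bis(phenylsulfonyl)cyclodeca-1,6-diene | C/C1=C\CC(S(=O)(=O)c2ccccc2)(S(=O)(=O)c2ccccc2)C/C=C(\C)CCC1 | intermediate
9 | (1E,6E)-1,7-dimethylcyclodeca-1,6-diene | C/C1=C\CCC/C=C(\C)CCC1 | intermediate
10 | (1S,5E,10S)-1,5-dimethyl-11-oxabicyclo[8.1.0]undec-5-ene (C9–C10 epoxide) | C[C@@]12O[C@H]1CCC/C=C(\C)CCC2 | intermediate
11 | tertiary C4 carbocation of the trans-decalin (12 without its C4 hydroxyl) | C[C@]12CCC[C+](C)[C@@H]1CCC[C@@H]2O | intermediate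
12 | (1R,4aS,5S,8aR)-1,4a-dimethyldecahydronaphthalene-1,5-diol (4α,9β-diol) | C[C@]12CCC[C@@](C)(O)[C@@H]1CCC[C@@H]2O | intermediate
13 | (4aR,5R,8aS)-5-hydroxy-5,8a-dimethyloctahydronaphthalen-1(2H)-one | C[C@]12CCC[C@@](C)(O)[C@@H]1CCCC2=O | intermediate
14 | trimethyl{[(4aR,5R,8aS)-5,8a-dimethyl-5-[(trimethylsilyl)oxy]-3,4,4a,5,6,7,8,8a-octahydronaphthalen-1-yl]oxy}silane | C[C@]12CCC[C@@](C)(O[Si](C)(C)C)[C@@H]1CCC=C2O[Si](C)(C)C | intermediate
15 | (4aR,5R,8aS)-5,8a-dimethyl-5-[(trimethylsilyl)oxy]-4a,5,6,7,8,8a-hexahydronaphthalen-1(4H)-one | C[C@]12CCC[C@@](C)(O[Si](C)(C)C)[C@@H]1CC=CC2=O | intermediate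
16 | 2-bromo-3,3-diethoxyprop-1-ene | C=C(Br)C(OCC)OCC | starting material
17 | (3,3-diethoxyprop-1-en-2-yl)lithium | [Li]C(=C)C(OCC)OCC | intermediate
18 | lithium bis(3,3-diethoxyprop-1-en-2-yl)cuprate | [Li+].CCOC(OCC)C(=C)[Cu-]C(=C)C(OCC)OCC | intermediate
19 | (3R,4aR,5R,8aS)-3-(3,3-diethoxyprop-1-en-2-yl)-5,8a-dimethyl-5-[(trimethylsilyl)oxy]octahydronaphthalen-1(2H)-one | C[C@]12CCC[C@@](C)(O[Si](C)(C)C)[C@@H]1C[C@@H](C(=C)C(OCC)OCC)CC2=O | intermediate
20 | (1R,3R,4aR,5R,8aS)-3-(3,3-diethoxyprop-1-en-2-yl)-5,8a-dimethyl-5-[(trimethylsilyl)oxy]decahydronaphthalen-1-ol | C[C@]12CCC[C@@](C)(O[Si](C)(C)C)[C@@H]1C[C@@H](C(=C)C(OCC)OCC)C[C@H]2O | intermediate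
21 | (S)-1-bromo-2-methylbutane | CC[C@H](C)CBr | starting material
22 | [(2S)-2-methylbutyl]magnesium bromide | CC[C@H](C)C[Mg]Br | intermediate
23 | (S)-3-methylpentanoic acid | CC[C@H](C)CC(=O)O | intermediate
24 | (3S)-3-methylpentanoic 2,4,6-trichlorobenzoic anhydride | CC[C@H](C)CC(=O)OC(=O)c1c(Cl)cc(Cl)cc1Cl | intermediate
25 | (1R,3R,4aR,5R,8aS)-3-(3,3-diethoxyprop-1-en-2-yl)-5,8a-dimethyl-5-[(trimethylsilyl)oxy]decahydronaphthalen-1-yl (3S)-3-methylpentanoate | C[C@]12CCC[C@@](C)(O[Si](C)(C)C)[C@@H]1C[C@@H](C(=C)C(OCC)OCC)C[C@H]2OC(=O)C[C@@H](C)CC | intermediate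
26 | (1R,3R,4aR,5R,8aS)-5-hydroxy-5,8a-dimethyl-3-(3-oxoprop-1-en-2-yl)decahydronaphthalen-1-yl (3S)-3-methylpentanoate | C[C@]12CCC[C@@](C)(O)[C@@H]1C[C@@H](C(=C)C=O)C[C@H]2OC(=O)C[C@@H](C)CC | intermediate
27 | 2-[(2R,4R,4aS,8R,8aR)-8-hydroxy-4a,8-dimethyl-4-{[(3S)-3-methylpentanoyl]oxy}decahydronaphthalen-2-yl]prop-2-enoic acid | C[C@]12CCC[C@@](C)(O)[C@@H]1C[C@@H](C(=C)C(=O)O)C[C@H]2OC(=O)C[C@@H](C)CC | target

**Step count**

Total: 15 steps. Longest linear sequence: 14 steps (1–11 and 13–15; step 12 makes the acyl fragment).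

**Steps most likely to fail**

Step 6. After ring closure the C4 cation may lose a proton from C3 or C15 faster than water adds; the activated epoxide may also be opened by water without ring closure, or the ring may close to the cis-decalin. The fallback separates ring closure from hydration. It sets out from 10, which would be cyclised under anhydrous Lewis-acid conditions (BF3·OEt2, CH2Cl2, −78 °C), where proton loss is the only exit. This should give the exocyclic alkene (1S,4aS,8aS)-8a-methyl-5-methylidenedecahydronaphthalen-1-ol F1 together with its ring-alkene isomer (1S,4aS,8aS)-5,8a-dimethyl-1,2,3,4,4a,7,8,8a-octahydronaphthalen-1-ol F2. The mixture would then be submitted to Mukaiyama hydration (Co(acac)2, PhSiH3, O2, THF, then Na2S2O3). Both isomers pass through the same tertiary C4 radical, which should take up oxygen on the equatorial α face away from the syn-axial C10 methyl, and the route is rejoined at 12.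

Step 3. Intermolecular alkylation of 7 (oligomerisation) may outrun closure of the ten-membered ring. The fallback replaces the SN2 closure by a metal-templated one and sets out from 4. The diol would be converted (ClCO2Me, pyridine) to the bis(methyl carbonate), dimethyl (2E,7E)-3,7-dimethylnona-2,7-diene-1,9-diyl biscarbonate F3. F3 and 6 would then be added slowly to Pd(PPh3)4/dppe in THF at reflux (Tsuji–Trost double allylic alkylation). Each carbonate ionises on zerovalent palladium to a π-allyl complex and releases its own methoxide base, and medium-ring closure on such complexes is a known strength of this reaction; the route is rejoined at 8.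

Step 5. Enantioface discrimination on the conformationally mobile ring may be weak, and over-oxidation to the bis-epoxide may erode the yield. The fallback moves the asymmetric epoxidation to the acyclic stage and sets out from 4.

- Sharpless asymmetric epoxidation of one of the two allylic alcohols (Ti(OiPr)4, L-(+)-diethyl tartrate, t-BuOOH 0.6 equiv, 4 Å sieves, CH2Cl2, −20 °C) should give [(2S,3S)-3-[(4E)-6-hydroxy-4-methylhex-4-en-1-yl]-3-methyloxiran-2-yl]methanol F4.
- Appel bromination (CBr4, PPh3) would give (2R,3S)-2-(bromomethyl)-3-[(4E)-6-bromo-4-methylhex-4-en-1-yl]-3-methyloxirane F5.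
- Ring closure with 6 and Cs2CO3 as in step 3 would give the epoxy bis-sulfone (1S,5E,10S)-1,5-dimethyl-8,8-bis(phenylsulfonyl)-11-oxabicyclo[8.1.0]undec-5-ene F6.
- Buffered reductive desulfonylation (Na(Hg), Na2HPO4, MeOH/THF, −20 °C) rejoins the route at 10.

**Further compounds**

F1 | step 6 | (1S,4aS,8aS)-8a-methyl-5-methylidenedecahydronaphthalen-1-ol | C[C@]12CCCC(=C)[C@@H]1CCC[C@@H]2O
F2 | step 6 | (1S,4aS,8aS)-5,8a-dimethyl-1,2,3,4,4a,7,8,8a-octahydronaphthalen-1-ol | C[C@]12CCC=C(C)[C@@H]1CCC[C@@H]2O
F3 | step 3 | dimethyl (2E,7E)-3,7-dimethylnona-2,7-diene-1,9-diyl biscarbonate | COC(=O)OC/C=C(\C)CCC/C(C)=C/COC(=O)OC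
F4 | step 5 | [(2S,3S)-3-[(4E)-6-hydroxy-4-methylhex-4-en-1-yl]-3-methyloxiran-2-yl]methanol | C[C@@]1(CCC/C(C)=C/CO)O[C@H]1CO
F5 | step 5 | (2R,3S)-2-(bromomethyl)-3-[(4E)-6-bromo-4-methylhex-4-en-1-yl]-3-methyloxirane | C[C@@]1(CCC/C(C)=C/CBr)O[C@H]1CBr
F6 | step 5 | (1S,5E,10S)-1,5-dimethyl-8,8-bis(phenylsulfonyl)-11-oxabicyclo[8.1.0]undec-5-ene | C[C@@]12O[C@H]1CC(S(=O)(=O)c3ccccc3)(S(=O)(=O)c3ccccc3)C/C=C(\C)CCC2
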